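Dielsianone is cut at the pyran ring: C4 is a single carbon on C4a, flanked by the C5 hydroxyl and by O1 on C8a, so it is traced to the formyl carbon of a 2,6-dihydroxybenzaldehyde, and C3–C2(CH3)2 to an isobutenyl nucleophile. One operation, an amine-catalysed borono-Mannich condensation followed by amine loss and oxa-6π ring closure, forges C3–C4 and O1–C2 and delivers the 2H-chromene with its alkene in place. The precursor is the fully substituted benzaldehyde 5, which already carries the methoxy group, both phenols and the (4-methoxyphenyl)acetyl side chain; it comes in two steps from 4-methoxyresorcinol. Oxidation of the benzylic methylene then gives the 1,2-diketone.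

Key step: step 3

Remark: the target has no stereocenter; the one stereocenter that appears on the way (the aminated carbon of adduct 8) is racemic and is erased in the same flask, so only the alkene geometry of 9 is specified.

Step 1
Reactants: 1 4-methoxybenzene-1,3-diol; 2 4-methoxyphenylacetic acid
Product: 3 1-(2,4-dihydroxy-5-methoxyphenyl)-2-(4-methoxyphenyl)ethan-1-one
Conditions: BF3·OEt2 (as solvent), 85 °C; then aq. NaOAc
Reagents that add atoms: none
Why: Friedel–Crafts (Nencki-type) acylation of a resorcinol by an arylacetic acid should take place at C6 of 1, which is ortho to one hydroxyl, para to the other and unhindered, whereas C2 is crowded by both hydroxyls and C5 is activated only by the methoxy group; the ketone formed is deactivated and held as a boron chelate, so a second acylation is not expected.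

Step 2
Reactants: 3 1-(2,4-dihydroxy-5-methoxyphenyl)-2-(4-methoxyphenyl)ethan-1-one; 4 hexamethylenetetramine
Product: 5 2,6-dihydroxy-3-methoxy-5-[(4-methoxyphenyl)acetyl]benzaldehyde
Conditions: 4 (2 equiv), CF3CO2H, 80 °C; then H2O, 60 °C
Reagents that add atoms: water, O
Why: Duff formylation, in which the iminium ion released from protonated 4 attacks C3 of 3, the only free ring carbon ortho to both hydroxyls (C6 is ortho to the acyl group and meta to both hydroxyls), an internal hydride shift raises the benzylamine to an iminium ion and water releases the aldehyde; the acidic medium keeps enolisation low, so the benzylic methylene and the less activated anisyl ring should stay out of play.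

Step 3
Reactants: 5 2,6-dihydroxy-3-methoxy-5-[(4-methoxyphenyl)acetyl]benzaldehyde; 6 (2-methylprop-1-en-1-yl)boronic acid
Product: 10 1-(5-hydroxy-8-methoxy-2,2-dimethyl-2H-chromen-6-yl)-2-(4-methoxyphenyl)ethan-1-one, via iminium boronate 7 (not isolated), via Mannich base 8 (not isolated), via ortho-quinone methide 9 (not isolated)
Conditions: 6 (1.5 equiv), Bn2NH (40 mol %), 1,4-dioxane, 90 °C
Reagents that add atoms: none
Why: Dibenzylamine condenses with the formyl group of 5 to an iminium ion, the phenoxide beside it binds 6 as a tetracoordinate boronate (7), and the 2-methylprop-1-enyl group migrates from boron to the iminium carbon within this complex to form C3–C4 (Mannich base 8). At 90 °C the benzylic amine is expelled with the help of the ortho hydroxyl to give ortho-quinone methide 9, whose 1-oxatriene closes by thermal disrotatory oxa-6π electrocyclization, joining the carbonyl oxygen to the dimethyl-bearing terminus (O1–C2) and forming the pyran ring while the amine returns to the cycle. The closest known reaction type is the amine-catalysed Petasis borono-Mannich condensation of salicylaldehydes with alkenylboronic acids to 2H-chromenes, and the last two events are those of the condensation of 2,4-dihydroxyaryl ketones with 3-methylbut-2-enal. No stereocenter remains, since the aminated carbon of 8 becomes sp2 C4 and C2 carries two methyl groups. The step needs the aldehyde to react in preference to the ketone, which is secured because the aryl ketone is conjugated, hindered and chelated and only the formyl-derived iminium sits next to the boron-bearing oxygen. It also needs closure through the oxygen next to the methoxy group: the other hydroxyl is locked in a hydrogen bond to the ketone and stays behind as the C5 hydroxyl, and the isomer closed through it would lose that hydrogen bond, so both rate and stability point to 10.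

Step 4
Reactants: 10 1-(5-hydroxy-8-methoxy-2,2-dimethyl-2H-chromen-6-yl)-2-(4-methoxyphenyl)ethan-1-one
Product: 11 dielsianone, 1-(5-hydroxy-8-methoxy-2,2-dimethyl-2H-chromen-6-yl)-2-(4-methoxyphenyl)ethane-1,2-dione
Conditions: SeO2 (1.5 equiv), 1,4-dioxane/H2O (20:1), 100 °C
Reagents that add atoms: selenium dioxide, O=[Se]=O
Why: Riley oxidation, in which SeO2 reacts through the enol of the aryl benzyl ketone at the methylene activated by both the carbonyl and the anisyl ring, and loss of selenium and water leaves the 1,2-diketone; the chromene alkene has no allylic hydrogen (C2 is quaternary) and so offers no ene pathway.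

Compound list
1 | 4-methoxybenzene-1,3-diol (4-methoxyresorcinol) | COc1ccc(O)cc1O | starting material
2 | 4-methoxyphenylacetic acid | COc1ccc(CC(=O)O)cc1 | starting material
3 | 1-(2,4-dihydroxy-5-methoxyphenyl)-2-(4-methoxyphenyl)ethan-1-one | COc1ccc(CC(=O)c2cc(OC)c(O)cc2O)cc1 | intermediate
4 | hexamethylenetetramine | C1N2CN3CN1CN(C2)C3 | starting material
5 | 2,6-dihydroxy-3-methoxy-5-[(4-methoxyphenyl)acetyl]benzaldehyde | O=Cc1c(O)c(C(=O)Cc2ccc(OC)cc2)cc(OC)c1O | intermediate
6 | (2-methylprop-1-en-1-yl)boronic acid | CC(C)=CB(O)O | starting material
7 | iminium boronate: N,N-dibenzyliminium ion of 5 whose oxygen next to the methoxy group is bound to boron as a dihydroxy(2-methylprop-1-enyl)borate (zwitterion) | COc1ccc(CC(=O)c2cc(OC)c(O[B-](O)(O)C=C(C)C)c(C=[N+](Cc3ccccc3)Cc3ccccc3)c2O)cc1 | intermediate (not isolated)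
8 | Mannich base: 1-{3-[1-(dibenzylamino)-3-methylbut-2-en-1-yl]-2,4-dihydroxy-5-methoxyphenyl}-2-(4-methoxyphenyl)ethan-1-one (racemic) | COc1ccc(CC(=O)c2cc(OC)c(O)c(C(C=C(C)C)N(Cc3ccccc3)Cc3ccccc3)c2O)cc1 | intermediate (not isolated)
9 | ortho-quinone methide: (6Z)-5-hydroxy-2-methoxy-4-[(4-methoxyphenyl)acetyl]-6-(3-methylbut-2-en-1-ylidene)cyclohexa-2,4-dien-1-one | O=C1C(OC)=CC(C(=O)Cc2ccc(OC)cc2)=C(O)/C1=C/C=C(C)C | intermediate (not isolated)
10 | 1-(5-hydroxy-8-methoxy-2,2-dimethyl-2H-chromen-6-yl)-2-(4-methoxyphenyl)ethan-1-one | COc1ccc(CC(=O)c2cc(OC)c3c(c2O)C=CC(C)(C)O3)cc1 | intermediate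
11 | dielsianone, 1-(5-hydroxy-8-methoxy-2,2-dimethyl-2H-chromen-6-yl)-2-(4-methoxyphenyl)ethane-1,2-dione | COc1ccc(C(=O)C(=O)c2cc(OC)c3c(c2O)C=CC(C)(C)O3)cc1 | target

Total step count: 4. Longest linear sequence: 4 steps (1 → 3 → 5 → 10 → 11).

Steps most likely to fail

Step 3. The formyl group is hydrogen-bonded and flanked by two oxygens, so iminium formation may be sluggish. Transfer of the trisubstituted alkenyl group may be slow enough for protodeboronation of 6 to win. Ring closure may also run in part through the ketone-side oxygen. The fallback sets out from 3 and comes back at 10, and fixes the ring oxygen before the carbon–carbon bond is made. Compound 3 is O-alkylated at its free 4-hydroxyl (the 2-hydroxyl is chelated to the ketone) with 3-chloro-3-methylbut-1-yne (K2CO3, KI, acetone, reflux) to give the aryl propargyl ether 1-{2-hydroxy-5-methoxy-4-[(2-methylbut-3-yn-2-yl)oxy]phenyl}-2-(4-methoxyphenyl)ethan-1-one F1. Heating F1 in N,N-diethylaniline at about 190 °C should bring about the aromatic propargyl Claisen rearrangement into C3, the only free ortho carbon, since the other carries the methoxy group. This gives the allenylphenol 1-[2,4-dihydroxy-5-methoxy-3-(3-methylbuta-1,2-dien-1-yl)phenyl]-2-(4-methoxyphenyl)ethan-1-one F2 (not isolated). A 1,5-hydrogen shift in F2 leads to quinone methide 9 and, by the same oxa-6π closure, to 10.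

Step 2. The iminium electrophile may attack the enolisable benzylic methylene (Mannich-type aminomethylation followed by ring closure onto the neighbouring hydroxyl). It may also attack the anisyl ring, or the benzylamine stage may be oxidised and hydrolysed incompletely. The fallback sets out from 3 and comes back at 10, so that no formylation is needed. Compound 3 is condensed with 3-methylbut-2-enal in the presence of ethylenediammonium diacetate (catalytic) in toluene at reflux. C3 of 3 should add to the enal-derived iminium ion, loss of water should give quinone methide 9, and 9 should close to 10. The carbon that formylation was to supply thus arrives as the carbonyl carbon of the enal, already bonded to C3 of the pyran. This detour makes no compound outside the list (entry F0).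

Step 4. The 1,2-diketone may be oxidised further or cleaved, and selenium electrophiles may attack the electron-rich chromene alkene or the phenol. The fallback sets out from 10 and comes back at 11, and separates the oxidation into nitrosation and hydrolysis. The enolate of 10 (t-BuOK, 2.2 equiv, THF, −20 to 0 °C) is nitrosated with isoamyl nitrite to give the α-oximino ketone 1-(5-hydroxy-8-methoxy-2,2-dimethyl-2H-chromen-6-yl)-2-(hydroxyimino)-2-(4-methoxyphenyl)ethan-1-one F3. Exchange deoximation of F3 with glyoxylic acid in aqueous THF at room temperature should release the diketone 11.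

Further compounds
F1 | step 3 | 1-{2-hydroxy-5-methoxy-4-[(2-methylbut-3-yn-2-yl)oxy]phenyl}-2-(4-methoxyphenyl)ethan-1-one | COc1ccc(CC(=O)c2cc(OC)c(OC(C)(C)C#C)cc2O)cc1
F2 | step 3 | 1-[2,4-dihydroxy-5-methoxy-3-(3-methylbuta-1,2-dien-1-yl)phenyl]-2-(4-methoxyphenyl)ethan-1-one | COc1ccc(CC(=O)c2cc(OC)c(O)c(C=C=C(C)C)c2O)cc1
F0 | step 2 | none | none
F3 | step 4 | 1-(5-hydroxy-8-methoxy-2,2-dimethyl-2H-chromen-6-yl)-2-(hydroxyimino)-2-(4-methoxyphenyl)ethan-1-one | COc1ccc(C(=NO)C(=O)c2cc(OC)c3c(c2O)C=CC(C)(C)O3)cc1
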